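A direct plan would formylate 5-bromo-2-methylaniline A1 to N-(5-bromo-2-methylphenyl)formamide A2, dehydrate this to 4-bromo-2-isocyano-1-methylbenzene A3, lithiate the methyl group and close the C2–C3 bond to 6-bromo-1H-indole A4, then brominate with NBS at C3 to 3,6-dibromo-1H-indole A5 and finally at C2.
Its weakest steps would be:
- the benzylic lithiation and ring closure, because a lithium amide next to an aryl bromide and an isocyanide would invite bromine–lithium exchange, aryne formation and addition to the isocyano carbon;
- the second bromination, at C2 of an N–H indole, because it would compete with attack on the benzo ring and oxidation to oxindoles and would leave a sensitive product in a mixture;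
- the formylation and dehydration, which would add two steps and a labile isocyanide without adding complexity.

The route inverts the usual order of ring construction. The pyrrole ring is bought with both bromines in place as 4,5-dibromo-1H-pyrrole-2-carbaldehyde, and the benzene ring is built onto it: the formyl carbon becomes C7 and the only ring C–H, pyrrole C3, becomes C3a. A bromo-Wittig reaction adds C6 with its bromine, C5 and C4 as an acetal; acid then closes the C3a–C4 bond, aromatises the new ring and frees N–H in one operation. All three bromines are fixed by connectivity, so no indole is brominated, no organolithium meets an aryl bromide and no isocyanide is made.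

Key step: step 3

Remark: compounds 1 and 3 are taken as commercially available; compound 7 is expected as a mixture of alkene isomers, probably rich in the isomer with bromine cis to the pyrrole ring, and is carried on unseparated.

Step 1
Reactants: 1 4,5-dibromo-1H-pyrrole-2-carbaldehyde
Product: 2 tert-butyl 2,3-dibromo-5-formyl-1H-pyrrole-1-carboxylate
Conditions: Boc2O (1.2 equiv), DMAP (0.1 equiv), MeCN, rt
Reagents that add atoms: di-tert-butyl dicarbonate, CC(C)(C)OC(=O)OC(=O)OC(C)(C)C
Why: DMAP-catalysed N-acylation (carbamate formation) of the acidic N–H of a 2-formylpyrrole should be clean, and it removes the proton that would quench the ylide in step 2 while making the formyl group more electrophilic.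

Step 2
Reactants: 3 [2-(1,3-dioxolan-2-yl)ethyl]triphenylphosphonium bromide; 2 tert-butyl 2,3-dibromo-5-formyl-1H-pyrrole-1-carboxylate
Product: 7 tert-butyl 2,3-dibromo-5-[2-bromo-3-(1,3-dioxolan-2-yl)prop-1-en-1-yl]-1H-pyrrole-1-carboxylate, via [2-(1,3-dioxolan-2-yl)ethylidene]triphenylphosphorane 4 (not isolated), via [1-bromo-2-(1,3-dioxolan-2-yl)ethyl]triphenylphosphonium bromide 5 (not isolated), via [1-bromo-2-(1,3-dioxolan-2-yl)ethylidene]triphenylphosphorane 6 (not isolated)
Conditions: 3 (1.5 equiv), NaN(SiMe3)2 (1.5 equiv), THF, −78 to 0 °C; ylide added to Br2 (1.5 equiv), THF, −78 °C; NaN(SiMe3)2 (1.5 equiv), −78 °C; then 2 (1.0 equiv), −78 °C to rt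
Reagents that add atoms: bromine, BrBr
Why: This is a Wittig olefination with an α-bromo ylide, the bromo analogue of the Stork–Zhao iodo-olefination: ylide 4 is brominated at carbon to salt 5, a second deprotonation gives 6, and 6 joins the formyl carbon (future C7) to the bromine-bearing carbon (future C6), so the bromine position is set by connectivity; an E/Z mixture is expected, and the amide base leaves no alkyllithium to exchange with the ring bromines.

Step 3
Reactants: 7 tert-butyl 2,3-dibromo-5-[2-bromo-3-(1,3-dioxolan-2-yl)prop-1-en-1-yl]-1H-pyrrole-1-carboxylate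
Product: 10 2,3,6-tribromo-1H-indole, via 2,3-dibromo-5-[2-bromo-3-(1,3-dioxolan-2-yl)prop-1-en-1-yl]-1H-pyrrole 8 (not isolated), via 2-[(2,3,6-tribromo-4,5-dihydro-1H-indol-4-yl)oxy]ethanol 9 (not isolated)
Conditions: TFA/CH2Cl2 (1:4), anhydrous, 0 °C to rt (40 °C if needed), dark; cold aq. NaHCO3 quench; rapid chromatography
Reagents that add atoms: none
Why: TFA first removes the carbamate (loss of 2-methylpropene and CO2) to give 8 and opens the dioxolane to an oxocarbenium ion at the future C4, which is attacked by pyrrole C3, the only unsubstituted ring position, to give 9; acid-promoted elimination of ethylene glycol across C4–C5 then aromatises the new ring. The closest known reaction type is the Natsume indole synthesis, the acid-mediated cyclisation of 4-(pyrrol-2-yl)butanal acetals onto pyrrole C3. The benzene ring closes at the C3a–C4 bond in a 6-exo-trig Friedel–Crafts mode with respect to the oxocarbenium C=O bond (6-enolendo with respect to the pyrrole C2=C3 bond). The only stereocentre formed, C4 of 9, is racemic and is destroyed on aromatisation. The step needs the chain to lie cis to the pyrrole on the C6=C7 bond, since only that isomer can reach C3; the other isomer should equilibrate under the same acid through reversible protonation at C6 to a pyrrol-2-ylcarbenium (azafulvenium) ion with free rotation about C6–C7, and irreversible aromatisation drains the reactive isomer. Closure at carbon and not at N1 is expected because under acid the nitrogen lone pair belongs to the aromatic sextet and any N,O-acetal would revert, and the bromines at C2, C3 and C6 need no control because they are fixed by connectivity.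

**Compound list**

1 | 4,5-dibromo-1H-pyrrole-2-carbaldehyde | O=Cc1cc(Br)c(Br)[nH]1 | starting material
2 | tert-butyl 2,3-dibromo-5-formyl-1H-pyrrole-1-carboxylate | CC(C)(C)OC(=O)n1c(C=O)cc(Br)c1Br | intermediate
3 | [2-(1,3-dioxolan-2-yl)ethyl]triphenylphosphonium bromide | [Br-].C1COC(CC[P+](c2ccccc2)(c2ccccc2)c2ccccc2)O1 | starting material
4 | [2-(1,3-dioxolan-2-yl)ethylidene]triphenylphosphorane | C1COC(CC=P(c2ccccc2)(c2ccccc2)c2ccccc2)O1 | intermediate
5 | [1-bromo-2-(1,3-dioxolan-2-yl)ethyl]triphenylphosphonium bromide (racemic) | [Br-].BrC(CC1OCCO1)[P+](c1ccccc1)(c1ccccc1)c1ccccc1 | intermediate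
6 | [1-bromo-2-(1,3-dioxolan-2-yl)ethylidene]triphenylphosphorane | BrC(CC1OCCO1)=P(c1ccccc1)(c1ccccc1)c1ccccc1 | intermediate
7 | tert-butyl 2,3-dibromo-5-[2-bromo-3-(1,3-dioxolan-2-yl)prop-1-en-1-yl]-1H-pyrrole-1-carboxylate (E/Z mixture) | CC(C)(C)OC(=O)n1c(C=C(Br)CC2OCCO2)cc(Br)c1Br | intermediate
8 | 2,3-dibromo-5-[2-bromo-3-(1,3-dioxolan-2-yl)prop-1-en-1-yl]-1H-pyrrole (E/Z mixture) | Brc1[nH]c(C=C(Br)CC2OCCO2)cc1Br | intermediate
9 | 2-[(2,3,6-tribromo-4,5-dihydro-1H-indol-4-yl)oxy]ethanol (racemic) | OCCOC1CC(Br)=Cc2[nH]c(Br)c(Br)c12 | intermediate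
10 | 2,3,6-tribromo-1H-indole | Brc1ccc2c(Br)c(Br)[nH]c2c1 | target

Total step count: 3. Longest linear sequence: 3 steps (from 1).

Steps most likely to fail

1. Step 3 (key step). The two alkene isomers of 8 may not interconvert fast enough under acid, or the vinylpyrrole may oligomerise or close at nitrogen before the benzene ring aromatises. The fallback sets out from 2 and comes back at 10; it closes the ring from a carbinol in which C7 is sp3, so no alkene geometry is required. A plain Wittig reaction of 2 with ylide 4 (from 3 and NaN(SiMe3)2 in THF) would give tert-butyl 2,3-dibromo-5-[3-(1,3-dioxolan-2-yl)prop-1-en-1-yl]-1H-pyrrole-1-carboxylate F1. Bromohydrin formation with NBS in wet THF at 0 °C would place the hydroxyl at the pyrrole-stabilised C7 and the bromine at C6, giving tert-butyl 2,3-dibromo-5-[2-bromo-3-(1,3-dioxolan-2-yl)-1-hydroxypropyl]-1H-pyrrole-1-carboxylate F2. TFA in CH2Cl2 would then cyclise the acetal onto pyrrole C3 and remove water, ethylene glycol and the carbamate to give 10.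

2. Step 2. The brominated ylide may exchange bromine with unbrominated ylide or eliminate, so that conversion to the vinyl bromide is poor. The fallback sets out from 2 and comes back at 7. Ramirez olefination of 2 (CBr4, PPh3, CH2Cl2, 0 °C) would give tert-butyl 2,3-dibromo-5-(2,2-dibromoethenyl)-1H-pyrrole-1-carboxylate F3. A trans-selective Negishi mono-alkylation with (1,3-dioxolan-2-ylmethyl)zinc bromide (PdCl2(DPEphos) cat., THF, 0 °C) would then replace the alkenyl bromine trans to the pyrrole, which should undergo oxidative addition to zerovalent palladium faster than the ring bromines. This returns 7 as the single isomer with bromine cis to the pyrrole ring, which the acid of step 3 would have to equilibrate before ring closure.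

3. Step 1. The carbamate on this electron-poor pyrrole may be transferred to the ylide or the amide base during step 2, leaving a pyrrolide whose formyl group no longer reacts. The fallback sets out from 1 and comes back at 10; the nitrogen carries a sulfonyl group through the ring closure and loses it in a separate last operation. NaH and TsCl in THF would give 4,5-dibromo-1-(4-methylbenzenesulfonyl)-1H-pyrrole-2-carbaldehyde F4. The bromo-Wittig reaction with 6, made from 3 as in step 2, would give 2,3-dibromo-5-[2-bromo-3-(1,3-dioxolan-2-yl)prop-1-en-1-yl]-1-(4-methylbenzenesulfonyl)-1H-pyrrole F5. TsOH·H2O in toluene at 80 °C would close and aromatise the benzene ring with the nitrogen blocked, giving 2,3,6-tribromo-1-(4-methylbenzenesulfonyl)-1H-indole F6. KOH in aqueous THF would remove the sulfonyl group to give 10.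

Further compounds
F1 | step 3 | tert-butyl 2,3-dibromo-5-[3-(1,3-dioxolan-2-yl)prop-1-en-1-yl]-1H-pyrrole-1-carboxylate (E/Z mixture) | CC(C)(C)OC(=O)n1c(C=CCC2OCCO2)cc(Br)c1Br
F2 | step 3 | tert-butyl 2,3-dibromo-5-[2-bromo-3-(1,3-dioxolan-2-yl)-1-hydroxypropyl]-1H-pyrrole-1-carboxylate (racemic diastereomer mixture) | CC(C)(C)OC(=O)n1c(C(O)C(Br)CC2OCCO2)cc(Br)c1Br
F3 | step 2 | tert-butyl 2,3-dibromo-5-(2,2-dibromoethenyl)-1H-pyrrole-1-carboxylate | CC(C)(C)OC(=O)n1c(C=C(Br)Br)cc(Br)c1Br
F4 | step 1 | 4,5-dibromo-1-(4-methylbenzenesulfonyl)-1H-pyrrole-2-carbaldehyde | Cc1ccc(cc1)S(=O)(=O)n1c(C=O)cc(Br)c1Br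
F5 | step 1 | 2,3-dibromo-5-[2-bromo-3-(1,3-dioxolan-2-yl)prop-1-en-1-yl]-1-(4-methylbenzenesulfonyl)-1H-pyrrole (E/Z mixture) | Cc1ccc(cc1)S(=O)(=O)n1c(C=C(Br)CC2OCCO2)cc(Br)c1Br
F6 | step 1 | 2,3,6-tribromo-1-(4-methylbenzenesulfonyl)-1H-indole | Cc1ccc(cc1)S(=O)(=O)n1c(Br)c(Br)c2ccc(Br)cc21
A1 | direct plan | 5-bromo-2-methylaniline | Cc1ccc(Br)cc1N
A2 | direct plan | N-(5-bromo-2-methylphenyl)formamide | Cc1ccc(Br)cc1NC=O
A3 | direct plan | 4-bromo-2-isocyano-1-methylbenzene | Cc1ccc(Br)cc1[N+]#[C-]
A4 | direct plan | 6-bromo-1H-indole | Brc1ccc2cc[nH]c2c1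
A5 | direct plan | 3,6-dibromo-1H-indole | Brc1ccc2c(Br)c[nH]c2c1
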